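**Plan**

1. Locants: C1 = ring CH carrying the side chain, C4 = ring CH(CH3), C5 = spiro atom, C6–C10 = six-membered ring (C7=C8, CH3 on C8, OH on C9), C1′ = first side-chain carbon.
2. Cuts, in order: (a) the C9 carbinol and the C7=C8 alkene, by Wharton transposition and epoxidation, back to a spiro 2-methylcyclohex-2-enone and its saturated ketone; (b) C1–C5, by radical conjugate addition, which opens the cyclopentane; (c) C1–C2, by ester enolate alkylation; (d) aryl–C4, by conjugate arylation of a crotonate.
3. Enabling feature: C5 stands 1,3 to both C7 and C9, which flank the methyl-bearing C8. C5 is therefore the β-carbon of a 3-alkyl-6-methylcyclohex-2-enone (a Birch-reduced 2-methylanisole), and either flanking carbon can later become the carbinol. C1, with the C1′ methyl branch and the chain beyond, is the α-carbon of (R)-citronellic acid, so the carboxyl group is a traceless radical precursor at C1.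
4. Forward: the arene fragment (steps 1–3) and the citronellate tail (steps 4–7) are joined at C1–C2 (step 8). The six-membered ring is unmasked from the arene (step 9), the five-membered ring closes onto it (step 10), the alkene and hydroxyl are placed (steps 11–14), and the acetate is set last.
5. Stereochemistry: C4 from rhodium-catalysed asymmetric arylation; C1′ from (R)-citronellic acid; the tail centre from iridium-catalysed asymmetric hydrogenation; C1 and C5 together from the C4-controlled radical closure; C9 from epoxidation anti to the C4 methyl group, kept through the Wharton step.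

Key step: step 10

Remark: the ligand antipode named in step 1 is that expected to give the (S)-benzylic centre, and the ligand enantiomer in step 6 is chosen so that the (7S) tail centre is formed; the sense of each catalytic step is to be confirmed on its first product and, in step 1, the antipodal ligand taken if it is the opposite.

**Route**

Step 1
Reactants: 1 (3-methoxy-4-methylphenyl)boronic acid; 2 tert-butyl (E)-but-2-enoate
Product: 3 tert-butyl (3S)-3-(3-methoxy-4-methylphenyl)butanoate
Conditions: Rh(acac)(C2H4)2 (3 mol%), (R)-BINAP, dioxane/H2O 10:1, 100 °C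
Reagents that add atoms: none
Why: Rhodium-catalysed asymmetric 1,4-addition of an arylboronic acid to an enoate (Hayashi–Miyaura reaction), in which the BINAP-bound aryl–rhodium species adds to one enantioface of the crotonate and sets the benzylic centre (the later C4) as S.

Step 2
Reactants: 3 tert-butyl (3S)-3-(3-methoxy-4-methylphenyl)butanoate
Product: 4 (3S)-3-(3-methoxy-4-methylphenyl)butan-1-ol
Conditions: LiAlH4, THF, 0 to 23 °C
Reagents that add atoms: none
Why: Hydride reduction of the ester to the primary alcohol, which does not touch the benzylic stereocentre.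

Step 3
Reactants: 4 (3S)-3-(3-methoxy-4-methylphenyl)butan-1-ol
Product: 5 4-[(2S)-4-iodobutan-2-yl]-2-methoxy-1-methylbenzene
Conditions: I2, PPh3, imidazole, CH2Cl2, 0 to 23 °C
Reagents that add atoms: iodine, II
Why: Appel-type iodination of a primary alcohol under neutral conditions at a non-stereogenic carbon.

Step 4
Reactants: 6 (3R)-3,7-dimethyloct-6-enoic acid ((R)-citronellic acid)
Product: 7 benzyl (3R)-3,7-dimethyloct-6-enoate
Conditions: BnBr, K2CO3, DMF, 23 °C
Reagents that add atoms: benzyl bromide, BrCc1ccccc1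
Why: Carboxylate O-alkylation (SN2) gives an ester that serves for the enolate alkylation and is later removed by the dissolving metal of step 9 without a separate hydrolysis.

Step 5
Reactants: 7 benzyl (3R)-3,7-dimethyloct-6-enoate
Product: 8 benzyl (3R,6E)-8-hydroxy-3,7-dimethyloct-6-enoate
Conditions: SeO2 (cat.), t-BuOOH, salicylic acid (cat.), CH2Cl2, 23 °C
Reagents that add atoms: tert-butyl hydroperoxide, CC(C)(C)OO
Why: Catalytic SeO2 allylic oxidation (ene reaction then [2,3]-sigmatropic shift) should hydroxylate the (E)-methyl group of the trisubstituted alkene and leave the ester and the C3 centre alone.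

Step 6
Reactants: 8 benzyl (3R,6E)-8-hydroxy-3,7-dimethyloct-6-enoate
Product: 9 benzyl (3R,7S)-8-hydroxy-3,7-dimethyloctanoate
Conditions: H2 (50 bar), [Ir(cod)(tBu-PHOX)]B[3,5-(CF3)2C6H3]4 (1 mol%, ligand enantiomer that gives the (7S) product), CH2Cl2, 23 °C
Reagents that add atoms: none
Why: Iridium-catalysed asymmetric hydrogenation of a trisubstituted (E)-2-methylallylic alcohol, in which the chiral P,N ligand selects the alkene face and sets C7 as S independently of the remote C3 centre, the homogeneous catalyst leaving the benzyl ester intact.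

Step 7
Reactants: 9 benzyl (3R,7S)-8-hydroxy-3,7-dimethyloctanoate
Product: 10 benzyl (3R,7S)-3,7-dimethyl-8-[(triisopropylsilyl)oxy]octanoate
Conditions: TIPSCl, imidazole, DMF, 23 °C
Reagents that add atoms: chlorotriisopropylsilane, CC(C)[Si](Cl)(C(C)C)C(C)C
Why: Silylation of the primary alcohol with a group that should survive LDA, dissolving metal, dilute acid, alkaline hydroperoxide and hydrazine.

Step 8
Reactants: 10 benzyl (3R,7S)-3,7-dimethyl-8-[(triisopropylsilyl)oxy]octanoate; 5 4-[(2S)-4-iodobutan-2-yl]-2-methoxy-1-methylbenzene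
Product: 12 benzyl (3R,7S)-2-[(3S)-3-(3-methoxy-4-methylphenyl)butyl]-3,7-dimethyl-8-[(triisopropylsilyl)oxy]octanoate (both C2 epimers), via lithium enolate 11 (not isolated)
Conditions: LDA, THF, −78 °C; then 5, DMPU, −78 to 0 °C
Reagents that add atoms: none
Why: Ester enolate alkylation (SN2) with the primary iodide joins the two fragments at C1–C2; the new centre is left uncontrolled on purpose because it becomes the planar radical of step 10.

Step 9
Reactants: 12 benzyl (3R,7S)-2-[(3S)-3-(3-methoxy-4-methylphenyl)butyl]-3,7-dimethyl-8-[(triisopropylsilyl)oxy]octanoate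
Product: 16 (3R,7S)-3,7-dimethyl-2-[(3S)-3-(4-methyl-3-oxocyclohex-1-en-1-yl)butyl]-8-[(triisopropylsilyl)oxy]octanoic acid (C2 epimers; ring methyl carbon also unset), via lithium aryl carboxylate 13 (not isolated), via lithium dienol ether carboxylate 14 (not isolated), via unconjugated enone acid 15 (not isolated)
Conditions: Li, NH3(l), THF, −78 °C; then t-BuOH, −78 to −33 °C; then 1 M aq. HCl, THF, 23 °C
Reagents that add atoms: water, O
Why: The dissolving metal first cleaves the benzyl ester at the benzylic C–O bond to the lithium carboxylate, which resists reduction, and then reduces the anisole to the 1-methoxycyclohexa-1,4-diene (Birch reduction); acid hydrolysis of the enol ether and conjugation of the β,γ-enone give the 3-alkyl-6-methylcyclohex-2-enone, whose ring methyl centre forms as a mixture that is erased in steps 11 and 12.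

Step 10
Reactants: 16 (3R,7S)-3,7-dimethyl-2-[(3S)-3-(4-methyl-3-oxocyclohex-1-en-1-yl)butyl]-8-[(triisopropylsilyl)oxy]octanoic acid
Product: 17 (1R,4S,5R)-4,8-dimethyl-1-[(2R,6S)-6-methyl-7-[(triisopropylsilyl)oxy]heptan-2-yl]spiro[4.5]decan-7-one (both C8 epimers)
Conditions: Ir[dF(CF3)ppy]2(dtbbpy)PF6 (2 mol%), K2HPO4, DMF (0.02 M), blue LEDs, 23 °C
Reagents that add atoms: none
Why: The photoexcited trivalent iridium complex oxidizes the carboxylate of 16, loss of CO2 leaves a nucleophilic secondary radical at C1, this adds to C5, the β-carbon of the enone, and the α-keto radical so formed is reduced by the divalent iridium species and protonated at C6. The closest known reaction types are the photoredox decarboxylative conjugate addition of aliphatic acids to enones and the radical spirocyclization onto 3-substituted cyclohexenones. The cyclopentane closes in the 5-exo-trig mode through a chair-like transition state; the 6-endo mode would have to attack the electron-poor α-carbon and is not expected. At C5 the rotamer about C4–C5 decides: the C4 methyl group should avoid the in-plane vinylic hydrogen on the enone α-carbon (allylic 1,3-strain) and lie next to the ring CH2 (the later C10), so that the α-carbon (the later C6) ends trans to it. At C1 the branched side chain should take the pseudo-equatorial place, trans to the C4 methyl group and beside the flat α-carbon instead of the ring CH2, which is also what 1- and 4-substituted hex-5-enyl radicals prefer. The step needs 5-exo regioselectivity (secured by the polarity of the enone) and the diastereoselectivity that puts the side chain cis to C6 and trans to the C4 methyl group (secured by the C4 stereocentre and the size of the C1 substituent); the centres at the acid α-carbon and at the ring methyl carbon of 16 are of no account, the first becoming the planar radical and the second being planarized in steps 11 and 12.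

Step 11
Reactants: 17 (1R,4S,5R)-4,8-dimethyl-1-[(2R,6S)-6-methyl-7-[(triisopropylsilyl)oxy]heptan-2-yl]spiro[4.5]decan-7-one
Product: 18 (1R,4S,5R)-4,8-dimethyl-1-[(2R,6S)-6-methyl-7-[(triisopropylsilyl)oxy]heptan-2-yl]-7-[(trimethylsilyl)oxy]spiro[4.5]dec-7-ene
Conditions: TMSCl, NaI, Et3N, MeCN, 23 °C
Reagents that add atoms: chlorotrimethylsilane, C[Si](C)(C)Cl
Why: Thermodynamic silyl enol ether formation (iodotrimethylsilane made in the flask, amine base) should favour the tetrasubstituted enol ether towards the methyl-bearing C8, the other α-carbon (C6) being a CH2 next to the spiro atom, and it erases the C8 mixture.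

Step 12
Reactants: 18 (1R,4S,5R)-4,8-dimethyl-1-[(2R,6S)-6-methyl-7-[(triisopropylsilyl)oxy]heptan-2-yl]-7-[(trimethylsilyl)oxy]spiro[4.5]dec-7-ene
Product: 19 (1R,4S,5R)-4,8-dimethyl-1-[(2R,6S)-6-methyl-7-[(triisopropylsilyl)oxy]heptan-2-yl]spiro[4.5]dec-8-en-7-one
Conditions: Pd(OAc)2 (1.1 equiv), MeCN, 23 °C
Reagents that add atoms: none
Why: Saegusa–Ito oxidation, in which divalent palladium is reduced to zerovalent palladium and β-hydride elimination towards the ring CH2 (C9) gives the conjugated 2-methylcyclohex-2-enone.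

Step 13
Reactants: 19 (1R,4S,5R)-4,8-dimethyl-1-[(2R,6S)-6-methyl-7-[(triisopropylsilyl)oxy]heptan-2-yl]spiro[4.5]dec-8-en-7-one
Product: 20 (1R,4S,5R,8S,9S)-8,9-epoxy-4,8-dimethyl-1-[(2R,6S)-6-methyl-7-[(triisopropylsilyl)oxy]heptan-2-yl]spiro[4.5]decan-7-one
Conditions: 30% aq. H2O2, NaOH (cat.), MeOH, 0 °C
Reagents that add atoms: hydrogen peroxide, OO
Why: Weitz–Scheffer nucleophilic epoxidation, in which hydroperoxide should add to C9 from the ring face that looks towards the hydrogen on C1, anti to the C4 methyl group that shields the other face of the C9–C10 edge, and so sets C8 and the C9–O bond (9S).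

Step 14
Reactants: 20 (1R,4S,5R,8S,9S)-8,9-epoxy-4,8-dimethyl-1-[(2R,6S)-6-methyl-7-[(triisopropylsilyl)oxy]heptan-2-yl]spiro[4.5]decan-7-one
Product: 23 (1R,4S,5S,9S)-4,8-dimethyl-1-[(2R,6S)-6-methyl-7-[(triisopropylsilyl)oxy]heptan-2-yl]spiro[4.5]dec-7-en-9-ol, via epoxy hydrazone 21 (not isolated), via alkenyl diazene 22 (not isolated)
Conditions: N2H4·H2O, AcOH (cat.), MeOH, 0 to 23 °C
Reagents that add atoms: none
Why: Wharton transposition, in which the hydrazone opens the epoxide to an alkenyl diazene that loses nitrogen, so that the carbonyl carbon becomes the alkene CH (C7) while the C9–O bond is not touched and keeps its configuration, as in the conversion of carvone oxide into trans-carveol.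

Step 15
Reactants: 23 (1R,4S,5S,9S)-4,8-dimethyl-1-[(2R,6S)-6-methyl-7-[(triisopropylsilyl)oxy]heptan-2-yl]spiro[4.5]dec-7-en-9-ol
Product: 24 (1R,4S,5S,9S)-1-[(2R,6S)-7-hydroxy-6-methylheptan-2-yl]-4,8-dimethylspiro[4.5]dec-7-en-9-ol
Conditions: TBAF, THF, 23 °C
Reagents that add atoms: none
Why: Fluoride cleavage of the silyl ether under conditions that leave the allylic alcohol alone.

Step 16
Reactants: 24 (1R,4S,5S,9S)-1-[(2R,6S)-7-hydroxy-6-methylheptan-2-yl]-4,8-dimethylspiro[4.5]dec-7-en-9-ol
Product: 25 (2S,6R)-6-[(1R,4S,5S,9S)-9-hydroxy-4,8-dimethylspiro[4.5]dec-7-en-1-yl]-2-methylheptyl acetate (CNP0304655.1)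
Conditions: AcCl (1.1 equiv), 2,4,6-collidine, CH2Cl2, −78 °C
Reagents that add atoms: acetyl chloride, CC(=O)Cl
Why: Kinetically selective acylation, the unhindered primary alcohol reacting much faster at low temperature than the secondary allylic alcohol that is flanked by the trisubstituted alkene and the spiro ring.

**Compound list**

1 | (3-methoxy-4-methylphenyl)boronic acid | OB(O)c1ccc(C)c(OC)c1 | starting material
2 | tert-butyl (E)-but-2-enoate | C/C=C/C(=O)OC(C)(C)C | starting material
3 | tert-butyl (3S)-3-(3-methoxy-4-methylphenyl)butanoate | CC(C)(C)OC(=O)C[C@H](C)c1ccc(C)c(OC)c1 | intermediate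
4 | (3S)-3-(3-methoxy-4-methylphenyl)butan-1-ol | OCC[C@H](C)c1ccc(C)c(OC)c1 | intermediate
5 | 4-[(2S)-4-iodobutan-2-yl]-2-methoxy-1-methylbenzene | ICC[C@H](C)c1ccc(C)c(OC)c1 | intermediate
6 | (3R)-3,7-dimethyloct-6-enoic acid ((R)-citronellic acid) | OC(=O)C[C@H](C)CCC=C(C)C | starting material
7 | benzyl (3R)-3,7-dimethyloct-6-enoate | O=C(OCc1ccccc1)C[C@H](C)CCC=C(C)C | intermediate
8 | benzyl (3R,6E)-8-hydroxy-3,7-dimethyloct-6-enoate | O=C(OCc1ccccc1)C[C@H](C)CC/C=C(\C)CO | intermediate
9 | benzyl (3R,7S)-8-hydroxy-3,7-dimethyloctanoate | O=C(OCc1ccccc1)C[C@H](C)CCC[C@H](C)CO | intermediate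
10 | benzyl (3R,7S)-3,7-dimethyl-8-[(triisopropylsilyl)oxy]octanoate | O=C(OCc1ccccc1)C[C@H](C)CCC[C@H](C)CO[Si](C(C)C)(C(C)C)C(C)C | intermediate
11 | lithium enolate of 10 | [Li+].[O-]C(OCc1ccccc1)=C[C@H](C)CCC[C@H](C)CO[Si](C(C)C)(C(C)C)C(C)C | intermediate (not isolated)
12 | benzyl (3R,7S)-2-[(3S)-3-(3-methoxy-4-methylphenyl)butyl]-3,7-dimethyl-8-[(triisopropylsilyl)oxy]octanoate, both C2 epimers | O=C(OCc1ccccc1)C(CC[C@H](C)c1ccc(C)c(OC)c1)[C@H](C)CCC[C@H](C)CO[Si](C(C)C)(C(C)C)C(C)C | intermediate
13 | lithium (3R,7S)-2-[(3S)-3-(3-methoxy-4-methylphenyl)butyl]-3,7-dimethyl-8-[(triisopropylsilyl)oxy]octanoate | [Li+].[O-]C(=O)C(CC[C@H](C)c1ccc(C)c(OC)c1)[C@H](C)CCC[C@H](C)CO[Si](C(C)C)(C(C)C)C(C)C | intermediate (not isolated)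
14 | lithium (3R,7S)-2-[(3S)-3-(5-methoxy-4-methylcyclohexa-1,4-dien-1-yl)butyl]-3,7-dimethyl-8-[(triisopropylsilyl)oxy]octanoate | [Li+].[O-]C(=O)C(CC[C@H](C)C1=CCC(C)=C(OC)C1)[C@H](C)CCC[C@H](C)CO[Si](C(C)C)(C(C)C)C(C)C | intermediate (not isolated)
15 | (3R,7S)-3,7-dimethyl-2-[(3S)-3-(4-methyl-5-oxocyclohex-1-en-1-yl)butyl]-8-[(triisopropylsilyl)oxy]octanoic acid | OC(=O)C(CC[C@H](C)C1=CCC(C)C(=O)C1)[C@H](C)CCC[C@H](C)CO[Si](C(C)C)(C(C)C)C(C)C | intermediate (not isolated)
16 | (3R,7S)-3,7-dimethyl-2-[(3S)-3-(4-methyl-3-oxocyclohex-1-en-1-yl)butyl]-8-[(triisopropylsilyl)oxy]octanoic acid, epimers at C2 and at the ring methyl carbon | OC(=O)C(CC[C@H](C)C1=CC(=O)C(C)CC1)[C@H](C)CCC[C@H](C)CO[Si](C(C)C)(C(C)C)C(C)C | intermediate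
17 | (1R,4S,5R)-4,8-dimethyl-1-[(2R,6S)-6-methyl-7-[(triisopropylsilyl)oxy]heptan-2-yl]spiro[4.5]decan-7-one, both C8 epimers; side chain cis to C6, C4 methyl cis to C10 | CC(C)[Si](C(C)C)(C(C)C)OC[C@@H](C)CCC[C@@H](C)[C@H]1CC[C@H](C)[C@@]12CC(=O)C(C)CC2 | intermediate
18 | (1R,4S,5R)-4,8-dimethyl-1-[(2R,6S)-6-methyl-7-[(triisopropylsilyl)oxy]heptan-2-yl]-7-[(trimethylsilyl)oxy]spiro[4.5]dec-7-ene | CC(C)[Si](C(C)C)(C(C)C)OC[C@@H](C)CCC[C@@H](C)[C@H]1CC[C@H](C)[C@@]12CC(O[Si](C)(C)C)=C(C)CC2 | intermediate
19 | (1R,4S,5R)-4,8-dimethyl-1-[(2R,6S)-6-methyl-7-[(triisopropylsilyl)oxy]heptan-2-yl]spiro[4.5]dec-8-en-7-one | CC(C)[Si](C(C)C)(C(C)C)OC[C@@H](C)CCC[C@@H](C)[C@H]1CC[C@H](C)[C@@]12CC(=O)C(C)=CC2 | intermediate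
20 | (1R,4S,5R,8S,9S)-8,9-epoxy-4,8-dimethyl-1-[(2R,6S)-6-methyl-7-[(triisopropylsilyl)oxy]heptan-2-yl]spiro[4.5]decan-7-one, epoxide on the ring face turned towards C1 | CC(C)[Si](C(C)C)(C(C)C)OC[C@@H](C)CCC[C@@H](C)[C@H]1CC[C@H](C)[C@@]12CC(=O)[C@@]3(C)O[C@H]3C2 | intermediate
21 | hydrazone of 20 at C7 | CC(C)[Si](C(C)C)(C(C)C)OC[C@@H](C)CCC[C@@H](C)[C@H]1CC[C@H](C)[C@@]12CC(=NN)[C@@]3(C)O[C@H]3C2 | intermediate (not isolated)
22 | 7-diazenyl derivative of 23 (alkenyl diazene) | CC(C)[Si](C(C)C)(C(C)C)OC[C@@H](C)CCC[C@@H](C)[C@H]1CC[C@H](C)[C@@]12CC(N=N)=C(C)[C@@H](O)C2 | intermediate (not isolated)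
23 | (1R,4S,5S,9S)-4,8-dimethyl-1-[(2R,6S)-6-methyl-7-[(triisopropylsilyl)oxy]heptan-2-yl]spiro[4.5]dec-7-en-9-ol | CC(C)[Si](C(C)C)(C(C)C)OC[C@@H](C)CCC[C@@H](C)[C@H]1CC[C@H](C)[C@@]12CC=C(C)[C@@H](O)C2 | intermediate
24 | (1R,4S,5S,9S)-1-[(2R,6S)-7-hydroxy-6-methylheptan-2-yl]-4,8-dimethylspiro[4.5]dec-7-en-9-ol | OC[C@@H](C)CCC[C@@H](C)[C@H]1CC[C@H](C)[C@@]12CC=C(C)[C@@H](O)C2 | intermediate
25 | (2S,6R)-6-[(1R,4S,5S,9S)-9-hydroxy-4,8-dimethylspiro[4.5]dec-7-en-1-yl]-2-methylheptyl acetate | CC(=O)OC[C@@H](C)CCC[C@@H](C)[C@H]1CC[C@H](C)[C@@]12CC=C(C)[C@@H](O)C2 | target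

**Count and risks**

Total step count: 16. Longest linear sequence: 13 steps (steps 4–16, from 6); the arm from 1 (steps 1–3, then 8–16) has 12.

The three steps most likely to fail:

1. Step 10. The closure may take place with the enone turned the other way about the C4–C5 bond, so that facial selectivity at C5 is low or reversed and the carbonyl-bearing arm ends on the side of the C4 methyl group. Conditions are unlikely to change this, so the fallback changes how the two arms of the six-membered ring are told apart. C5 is stereogenic only because these arms differ, and the 2-methylcyclohexanone can be developed in either direction. The fallback sets out from 16 and comes back at 23. The spiro-epimeric ketone F1, formed from 16 under the conditions of step 10 and separated from 17 if both arise, would be converted with TMSCl, NaI and Et3N into the thermodynamic silyl enol ether F2 and with Pd(OAc)2 into the enone F3, whose carbonyl carbon is now C9. Instead of epoxidation and Wharton transposition, a CBS reduction ((R)-Me-CBS oxazaborolidine, catecholborane, toluene, −78 °C) would then deliver hydride under reagent control to give the 9S alcohol 23 directly.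

2. Step 14. Hydrazone formation at a ketone placed between a CH2 next to the spiro atom and a fully substituted epoxide carbon may be slow, and the epoxy hydrazone may be diverted by attack of hydrazine on the epoxide or by reduction. The step also passes on whatever facial selectivity step 13 achieved at C9. The fallback sets out from 19, comes back at 23, and replaces both the nucleophilic epoxidation and the hydrazine step. Luche reduction (NaBH4, CeCl3·7H2O, MeOH, −78 °C) should deliver hydride to C7 from the face away from the C1 side chain and give the allylic alcohol F4. Hydroxyl-directed epoxidation (VO(acac)2, t-BuOOH, CH2Cl2) then places the oxygen syn to that hydroxyl, on the face required at C9, in the epoxy alcohol F5. Acylation with 1,1′-thiocarbonyldiimidazole gives the thiocarbonylimidazolide F6. Bu3SnH with AIBN in toluene at 80 °C then generates the C7 radical, which opens the epoxide to the C7=C8 alkene and the C9 alkoxy radical, reduced to 23 (radical deoxygenative epoxide opening of the Barton–McCombie type).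

3. Step 9. Three reductive events share one flask: carbonyl reduction may compete with benzylic C–O cleavage of the ester, the lithium carboxylate may be too poorly soluble for complete arene reduction, and the acid-mediated conjugation on the advanced intermediate may cost the silyl ether or epimerize the ring-bound methine (C4) through the exocyclic dienol. The fallback sets out from 4 and comes back at 14; it moves the dissolving-metal step to the small fragment and removes the ester with hydroxide. Birch reduction of 4 (Li, NH3, t-BuOH, THF) gives the dienol ether alcohol F7. MsCl and Et3N give the mesylate F8, and NaI with NaHCO3 in acetone the iodide F9, without exposing the enol ether to acid or iodine. Alkylation of the lithium enolate 11 with F9 gives the benzyl ester F10. LiOH in THF/MeOH/H2O then gives the carboxylate 14, which is hydrolysed and conjugated to 16 as in the last stage of step 9.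

Further compounds
F1 | step 10 | (1R,4S,5S)-4,8-dimethyl-1-[(2R,6S)-6-methyl-7-[(triisopropylsilyl)oxy]heptan-2-yl]spiro[4.5]decan-9-one, ketone arm cis to the C4 methyl group | CC(C)[Si](C(C)C)(C(C)C)OC[C@@H](C)CCC[C@@H](C)[C@H]1CC[C@H](C)[C@@]12CCC(C)C(=O)C2
F2 | step 10 | 9-[(trimethylsilyl)oxy]spiro[4.5]dec-8-ene derived from F1 | CC(C)[Si](C(C)C)(C(C)C)OC[C@@H](C)CCC[C@@H](C)[C@H]1CC[C@H](C)[C@@]12CCC(C)=C(O[Si](C)(C)C)C2
F3 | step 10 | (1R,4S,5S)-4,8-dimethyl-1-[(2R,6S)-6-methyl-7-[(triisopropylsilyl)oxy]heptan-2-yl]spiro[4.5]dec-7-en-9-one | CC(C)[Si](C(C)C)(C(C)C)OC[C@@H](C)CCC[C@@H](C)[C@H]1CC[C@H](C)[C@@]12CC=C(C)C(=O)C2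
F4 | step 14 | 4,8-dimethyl-1-[(2R,6S)-6-methyl-7-[(triisopropylsilyl)oxy]heptan-2-yl]spiro[4.5]dec-8-en-7-ol, hydroxyl on the ring face turned towards C1 | CC(C)[Si](C(C)C)(C(C)C)OC[C@@H](C)CCC[C@@H](C)[C@H]1CC[C@H](C)[C@@]12C[C@@H](O)C(C)=CC2
F5 | step 14 | 8,9-epoxy-4,8-dimethyl-1-[(2R,6S)-6-methyl-7-[(triisopropylsilyl)oxy]heptan-2-yl]spiro[4.5]decan-7-ol, epoxide cis to the hydroxyl | CC(C)[Si](C(C)C)(C(C)C)OC[C@@H](C)CCC[C@@H](C)[C@H]1CC[C@H](C)[C@@]12C[C@@H](O)[C@@]3(C)O[C@H]3C2
F6 | step 14 | O-(imidazol-1-ylthiocarbonyl) derivative of F5 | CC(C)[Si](C(C)C)(C(C)C)OC[C@@H](C)CCC[C@@H](C)[C@H]1CC[C@H](C)[C@@]12C[C@@H](OC(=S)n3ccnc3)[C@@]4(C)O[C@H]4C2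
F7 | step 9 | (3S)-3-(5-methoxy-4-methylcyclohexa-1,4-dien-1-yl)butan-1-ol | OCC[C@H](C)C1=CCC(C)=C(OC)C1
F8 | step 9 | (3S)-3-(5-methoxy-4-methylcyclohexa-1,4-dien-1-yl)butyl methanesulfonate | CS(=O)(=O)OCC[C@H](C)C1=CCC(C)=C(OC)C1
F9 | step 9 | 5-[(2S)-4-iodobutan-2-yl]-1-methoxy-2-methylcyclohexa-1,4-diene | ICC[C@H](C)C1=CCC(C)=C(OC)C1
F10 | step 9 | benzyl (3R,7S)-2-[(3S)-3-(5-methoxy-4-methylcyclohexa-1,4-dien-1-yl)butyl]-3,7-dimethyl-8-[(triisopropylsilyl)oxy]octanoate | O=C(OCc1ccccc1)C(CC[C@H](C)C1=CCC(C)=C(OC)C1)[C@H](C)CCC[C@H](C)CO[Si](C(C)C)(C(C)C)C(C)C
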